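**Strategy.** Rings A and B are disconnected together at C8–C9 and C5–C10. The feature exploited is that the ring-fusion alkene carbon C10 (C1=C10, ring A) sits between the quaternary stereocentre C9 and the methine C5 of ring B: this is the footprint of a diene adding to the α,β-bond of a 2,3-dienoate whose γ-carbon is C1. One thermal intramolecular Diels–Alder reaction of an acyclic, enantiopure (aS)-allenoate bearing a gem-dimethyl tether and an (E,Z)-diene thus forms both bonds, both rings and the three stereocentres C5, C8 and C9. The ester is then turned into a phenyltetrazolyl sulfone and joined to a separately made, enantiopure 1,2-dioxane aldehyde.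

Key step: step 8

Assumption and conventions: methyl 4,4-dimethyl-5-oxopentanoate (1) and geranyl benzoate (17) are taken to be catalogue chemicals; decalin atoms are cited by terpenoid numbers (C1=C10 alkene, C4 gem-dimethyl carbon, C5 ring-fusion CH, C8 CH–CH3, C9 quaternary carbon); the (aS) allene axis, which arises from the (R)-mesylate by anti displacement, is the one that leads to (9R); TBDPS = tert-butyldiphenylsilyl.

**Branch 1: decalin sulfone (steps 1–12)**

Step 1
Reactants: 1 methyl 4,4-dimethyl-5-oxopentanoate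
Product: 2 methyl (5E)-6-iodo-4,4-dimethylhex-5-enoate
Conditions: CrCl2, CHI3, THF, 0 °C → rt
Reagents that add atoms: iodoform, IC(I)I
Why: Takai iodo-olefination: the gem-dichromium reagent formed from CHI3 and CrCl2 adds to the non-enolisable neopentyl aldehyde and anti elimination should give the (E)-iodoalkene, the ester being inert to organochromium species.

Step 2
Reactants: 2 methyl (5E)-6-iodo-4,4-dimethylhex-5-enoate; 3 (Z)-prop-1-en-1-ylboronic acid
Product: 4 methyl (5E,7Z)-4,4-dimethylnona-5,7-dienoate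
Conditions: Pd(PPh3)4 (5 mol %), K3PO4, dioxane/H2O, 50 °C
Reagents that add atoms: none
Why: Suzuki–Miyaura coupling of an alkenyl iodide with an alkenylboronic acid proceeds with retention at both partners, so the (5E) geometry of 2 and the (Z) geometry of 3 should be carried into the diene.

Step 3
Reactants: 4 methyl (5E,7Z)-4,4-dimethylnona-5,7-dienoate
Product: 5 (5E,7Z)-N-methoxy-N,4,4-trimethylnona-5,7-dienamide
Conditions: MeNHOMe·HCl, i-PrMgCl, THF, −20 → 0 °C
Reagents that add atoms: N,O-dimethylhydroxylamine hydrochloride, CNOC.Cl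
Why: Weinreb amide formation by aminolysis of the methyl ester with the chloromagnesium amide is fast at low temperature and leaves the diene untouched.

Step 4
Reactants: 5 (5E,7Z)-N-methoxy-N,4,4-trimethylnona-5,7-dienamide; 6 prop-1-yn-1-ylmagnesium bromide
Product: 7 (8E,10Z)-7,7-dimethyldodeca-8,10-dien-2-yn-4-one
Conditions: THF, 0 °C; then aq. NH4Cl
Reagents that add atoms: none
Why: Weinreb ketone synthesis: the alkynyl Grignard reagent adds once because the magnesium-chelated tetrahedral intermediate survives until work-up, so the ynone should form without over-addition.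

Step 5
Reactants: 7 (8E,10Z)-7,7-dimethyldodeca-8,10-dien-2-yn-4-one
Product: 8 (4R,8E,10Z)-7,7-dimethyldodeca-8,10-dien-2-yn-4-ol
Conditions: RuCl[(R,R)-TsDPEN](p-cymene) (1 mol %), i-PrOH, rt
Reagents that add atoms: none
Why: Noyori asymmetric transfer hydrogenation of an alkynyl ketone: the ruthenium hydride of the (R,R)-diamine complex distinguishes the alkynyl from the alkyl flank and should deliver hydride to the face that gives the (4R)-carbinol, while C=C bonds are not reduced.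

Step 6
Reactants: 8 (4R,8E,10Z)-7,7-dimethyldodeca-8,10-dien-2-yn-4-ol
Product: 9 (4R,8E,10Z)-7,7-dimethyldodeca-8,10-dien-2-yn-4-yl methanesulfonate
Conditions: MsCl, Et3N, CH2Cl2, −78 °C
Reagents that add atoms: methanesulfonyl chloride, CS(=O)(=O)Cl
Why: O-sulfonylation does not touch the C–O bond, so the (4R) configuration is retained in the mesylate, which is used without storage.

Step 7
Reactants: 9 (4R,8E,10Z)-7,7-dimethyldodeca-8,10-dien-2-yn-4-yl methanesulfonate
Product: 10 methyl (aS,8E,10Z)-2,7,7-trimethyldodeca-2,3,8,10-tetraenoate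
Conditions: Pd(PPh3)4 (5 mol %), CO (1 atm), MeOH, 2,6-lutidine, THF, −20 °C → rt
Reagents that add atoms: carbon monoxide, [C-]#[O+]; methanol, CO
Why: Palladium-catalysed alkoxycarbonylation of a propargylic mesylate: zerovalent palladium displaces the mesylate anti in SN2′ fashion at the methyl-bearing alkyne carbon, and CO insertion and methanolysis with retention should transfer the (4R) centre into the (aS) allene axis.

Step 8
Reactants: 10 methyl (aS,8E,10Z)-2,7,7-trimethyldodeca-2,3,8,10-tetraenoate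
Product: 11 methyl (1R,2R,4aS)-1,2,5,5-tetramethyl-1,2,4a,5,6,7-hexahydronaphthalene-1-carboxylate
Conditions: toluene (0.01 M), BHT (5 mol %), 120 °C, sealed tube, Ar
Reagents that add atoms: none
Why: Proposed new method: a concerted, suprafacial [4+2] cycloaddition in which the (E,Z)-diene C5=C6–C7=C8 adds across the electron-poor α,β-bond C9=C10 of the allenoate and forms C5–C10 and C8–C9; the closest known reaction types are intramolecular Diels–Alder reactions of allenic esters at their α,β-bond and of (Z)-dienes, and intermolecular allenoate cycloadditions with axis-to-centre chirality transfer. Ring B closes as the cycloadduct ring (C5 to C10), and ring A closes as the six-membered tether ring C10–C1–C2–C3–C4–C5, in which the untouched allene π-bond becomes the endocyclic C1=C10 alkene. C9 is set by the allene axis, because the p-orbitals of C9=C10 lie in the plane of the C1 substituents and the three-carbon tether can deliver the diene only to the lobe on the C2 side, so the (aS) axis should give (9R). C5 and C8 are set relative to each other by the diene geometry (H5 and the C8 methyl group both occupy inside positions and end up cis) and relative to C9 by the ester-exo, methyl-endo orientation. That orientation is the selectivity the step needs, and it should be secured by the (Z)-methyl group, which lies next to the exo position and is better accommodated by the flat ester than by the α-methyl group, as in cycloadditions of α-methylacrylates. The gem-dimethyl group favours the folded conformer, heating without a Lewis acid protects the allene axis and the (Z)-alkene, and the absence of hydrogen at C9 keeps the alkene at C1=C10.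

Step 9
Reactants: 11 methyl (1R,2R,4aS)-1,2,5,5-tetramethyl-1,2,4a,5,6,7-hexahydronaphthalene-1-carboxylate
Product: 12 methyl (1R,2R,4aS)-1,2,5,5-tetramethyl-1,2,3,4,4a,5,6,7-octahydronaphthalene-1-carboxylate
Conditions: H2 (3 atm), RhCl(PPh3)3 (5 mol %), toluene/EtOH, rt
Reagents that add atoms: none
Why: Homogeneous hydrogenation with RhCl(PPh3)3 should reduce the cis-disubstituted C6=C7 alkene far faster than the hindered trisubstituted C1=C10 alkene and without double-bond migration, so no stereocentre is touched.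

Step 10
Reactants: 12 methyl (1R,2R,4aS)-1,2,5,5-tetramethyl-1,2,3,4,4a,5,6,7-octahydronaphthalene-1-carboxylate
Product: 13 [(1R,2R,4aS)-1,2,5,5-tetramethyl-1,2,3,4,4a,5,6,7-octahydronaphthalen-1-yl]methanol
Conditions: LiAlH4, THF, 0 °C → reflux
Reagents that add atoms: none
Why: Hydride reduction of the hindered ester with LiAlH4 gives the primary alcohol, and the quaternary C9 cannot epimerise.

Step 11
Reactants: 13 [(1R,2R,4aS)-1,2,5,5-tetramethyl-1,2,3,4,4a,5,6,7-octahydronaphthalen-1-yl]methanol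
Product: 14 1-phenyl-5-({[(1R,2R,4aS)-1,2,5,5-tetramethyl-1,2,3,4,4a,5,6,7-octahydronaphthalen-1-yl]methyl}sulfanyl)-1H-tetrazole
Conditions: 1-phenyl-1H-tetrazole-5-thiol, PPh3, DIAD, THF, 0 → 50 °C
Reagents that add atoms: 1-phenyl-1H-tetrazole-5-thiol, Sc1nnnn1-c1ccccc1
Why: Mitsunobu thioetherification: the acidic, soft tetrazolethiol displaces the oxyphosphonium group of the primary, neopentyl-type alcohol, and warming should compensate for the hindered SN2 trajectory.

Step 12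
Reactants: 14 1-phenyl-5-({[(1R,2R,4aS)-1,2,5,5-tetramethyl-1,2,3,4,4a,5,6,7-octahydronaphthalen-1-yl]methyl}sulfanyl)-1H-tetrazole
Product: 16 1-phenyl-5-({[(1R,2R,4aS)-1,2,5,5-tetramethyl-1,2,3,4,4a,5,6,7-octahydronaphthalen-1-yl]methyl}sulfonyl)-1H-tetrazole, via sulfoxide 15 (not isolated)
Conditions: (NH4)6Mo7O24·4H2O (10 mol %), 30% H2O2, EtOH, 0 °C → rt
Reagents that add atoms: hydrogen peroxide, OO
Why: Molybdate-catalysed sulfide oxidation with H2O2 passes through the sulfoxide to the sulfone and, without a directing group, should leave the hindered trisubstituted alkene unepoxidised.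

**Branch 2: dioxane aldehyde (steps 13–22)**

Step 13
Reactants: 17 (2E)-3,7-dimethylocta-2,6-dien-1-yl benzoate (geranyl benzoate)
Product: 19 (2E)-3-methyl-6-oxohex-2-en-1-yl benzoate, via ozonide 18 (not isolated)
Conditions: O3 (1 equiv, Sudan Red 7B end-point), CH2Cl2, −78 °C; then PPh3, −78 °C → rt
Reagents that add atoms: ozone, [O-][O+]=O
Why: Chemoselective ozonolysis: ozone attacks the electron-rich terminal trisubstituted alkene much faster than the 2,3-alkene deactivated by the allylic benzoate, and phosphine reduction of the ozonide should give the aldehyde.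

Step 14
Reactants: 19 (2E)-3-methyl-6-oxohex-2-en-1-yl benzoate; 20 (4S)-4-benzyl-3-propanoyl-1,3-oxazolidin-2-one
Product: 22 (4S)-4-benzyl-3-[(2S,3R,6E)-8-(benzoyloxy)-3-hydroxy-2,6-dimethyloct-6-enoyl]-1,3-oxazolidin-2-one, via dibutylboron (Z)-enolate 21 (not isolated)
Conditions: Bu2BOTf, Et3N, CH2Cl2, −78 → 0 °C; 19, −78 → 0 °C; then pH 7 buffer, MeOH, H2O2
Reagents that add atoms: none
Why: Evans syn-aldol reaction: the (Z)-boron enolate reacts through a closed chair transition state on the face opposite the benzyl group, which should set the methyl-bearing centre (2S, the future C2 of the acid) and the syn carbinol (3R) in one step.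

Step 15
Reactants: 22 (4S)-4-benzyl-3-[(2S,3R,6E)-8-(benzoyloxy)-3-hydroxy-2,6-dimethyloct-6-enoyl]-1,3-oxazolidin-2-one
Product: 23 (2E,6R,7R)-6,8-dihydroxy-3,7-dimethyloct-2-en-1-yl benzoate
Conditions: LiBH4, MeOH (1 equiv), THF, 0 °C
Reagents that add atoms: none
Why: Reductive cleavage of the N-acyloxazolidinone with LiBH4 is much faster than reduction of the benzoate and should give the 1,3-diol and the recoverable auxiliary without touching either stereocentre.

Step 16
Reactants: 23 (2E,6R,7R)-6,8-dihydroxy-3,7-dimethyloct-2-en-1-yl benzoate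
Product: 24 (2E,6R,7R)-8-[(tert-butyldiphenylsilyl)oxy]-6-hydroxy-3,7-dimethyloct-2-en-1-yl benzoate
Conditions: TBDPSCl, imidazole, CH2Cl2, 0 °C
Reagents that add atoms: tert-butyl(chloro)diphenylsilane, CC(C)(C)[Si](Cl)(c1ccccc1)c1ccccc1
Why: Silylation with the bulky chlorosilane is selective for the primary over the secondary hydroxyl group.

Step 17
Reactants: 24 (2E,6R,7R)-8-[(tert-butyldiphenylsilyl)oxy]-6-hydroxy-3,7-dimethyloct-2-en-1-yl benzoate
Product: 25 (2E,6R,7R)-8-[(tert-butyldiphenylsilyl)oxy]-6-[(methanesulfonyl)oxy]-3,7-dimethyloct-2-en-1-yl benzoate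
Conditions: MsCl, Et3N, CH2Cl2, 0 °C
Reagents that add atoms: methanesulfonyl chloride, CS(=O)(=O)Cl
Why: Mesylation of the secondary alcohol retains its (R) configuration and provides the leaving group for the later inverting ring closure.

Step 18
Reactants: 25 (2E,6R,7R)-8-[(tert-butyldiphenylsilyl)oxy]-6-[(methanesulfonyl)oxy]-3,7-dimethyloct-2-en-1-yl benzoate
Product: 26 (2R,3R,6E)-1-[(tert-butyldiphenylsilyl)oxy]-8-hydroxy-2,6-dimethyloct-6-en-3-yl methanesulfonate
Conditions: K2CO3, MeOH, 0 °C → rt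
Reagents that add atoms: none
Why: Base-catalysed transesterification removes the benzoate under conditions in which the secondary mesylate and the silyl ether should be stable.

Step 19
Reactants: 26 (2R,3R,6E)-1-[(tert-butyldiphenylsilyl)oxy]-8-hydroxy-2,6-dimethyloct-6-en-3-yl methanesulfonate
Product: 27 (2R,3R)-1-[(tert-butyldiphenylsilyl)oxy]-5-[(2R,3R)-3-(hydroxymethyl)-2-methyloxiran-2-yl]-2-methylpentan-3-yl methanesulfonate
Conditions: Ti(OiPr)4 (10 mol %), D-(−)-diethyl tartrate (12 mol %), t-BuOOH, 4 Å MS, CH2Cl2, −20 °C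
Reagents that add atoms: tert-butyl hydroperoxide, CC(C)(C)OO
Why: Katsuki–Sharpless asymmetric epoxidation of the (E)-trisubstituted allylic alcohol: the titanium D-(−)-tartrate complex should deliver oxygen by reagent control to the face that gives the (2R,3R)-epoxy alcohol.

Step 20
Reactants: 27 (2R,3R)-1-[(tert-butyldiphenylsilyl)oxy]-5-[(2R,3R)-3-(hydroxymethyl)-2-methyloxiran-2-yl]-2-methylpentan-3-yl methanesulfonate
Product: 28 (2R,3R,6S,7R)-1-[(tert-butyldiphenylsilyl)oxy]-6-hydroperoxy-7,8-dihydroxy-2,6-dimethyloctan-3-yl methanesulfonate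
Conditions: anhydrous H2O2 in Et2O, H3PMo12O40 (5 mol %), rt
Reagents that add atoms: hydrogen peroxide, OO
Why: Acid-catalysed perhydrolysis of an epoxide: H2O2 should open the 2,3-epoxy alcohol at the tertiary carbon remote from the hydroxymethyl group with inversion, which installs the tertiary hydroperoxide with (6S) configuration.

Step 21
Reactants: 28 (2R,3R,6S,7R)-1-[(tert-butyldiphenylsilyl)oxy]-6-hydroperoxy-7,8-dihydroxy-2,6-dimethyloctan-3-yl methanesulfonate
Product: 29 (1R)-1-[(3S,6S)-6-{(2R)-1-[(tert-butyldiphenylsilyl)oxy]propan-2-yl}-3-methyl-1,2-dioxan-3-yl]ethane-1,2-diol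
Conditions: KOt-Bu (1.05 equiv), 18-crown-6, THF (0.01 M), 0 °C → rt
Reagents that add atoms: none
Why: Intramolecular alkylation of a hydroperoxide (6-exo-tet SN2): the peroxy anion, far more acidic and nucleophilic than the alcohols, should displace the secondary mesylate with inversion and close the 1,2-dioxane, the ring CH centre becoming (S).

Step 22
Reactants: 29 (1R)-1-[(3S,6S)-6-{(2R)-1-[(tert-butyldiphenylsilyl)oxy]propan-2-yl}-3-methyl-1,2-dioxan-3-yl]ethane-1,2-diol
Product: 30 (3S,6S)-6-{(2R)-1-[(tert-butyldiphenylsilyl)oxy]propan-2-yl}-3-methyl-1,2-dioxane-3-carbaldehyde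
Conditions: NaIO4, THF/pH 7 buffer, 0 °C
Reagents that add atoms: none
Why: Periodate cleavage of the terminal 1,2-diol (Malaprade reaction) gives the non-enolisable α-peroxy aldehyde, dialkyl peroxides being inert to periodate.

**Union and endgame (steps 23–26)**

Step 23
Reactants: 16 1-phenyl-5-({[(1R,2R,4aS)-1,2,5,5-tetramethyl-1,2,3,4,4a,5,6,7-octahydronaphthalen-1-yl]methyl}sulfonyl)-1H-tetrazole; 30 (3S,6S)-6-{(2R)-1-[(tert-butyldiphenylsilyl)oxy]propan-2-yl}-3-methyl-1,2-dioxane-3-carbaldehyde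
Product: 32 tert-butyl{(2R)-2-[(3S,6S)-6-methyl-6-{(E)-2-[(1S,2R,4aS)-1,2,5,5-tetramethyl-1,2,3,4,4a,5,6,7-octahydronaphthalen-1-yl]ethenyl}-1,2-dioxan-3-yl]propoxy}diphenylsilane, via potassium β-alkoxy sulfone 31 (not isolated)
Conditions: KN(SiMe3)2 added to 16 + 30, DME, −60 °C → rt
Reagents that add atoms: none
Why: Julia–Kocienski olefination: the metalated sulfone adds to the non-enolisable aldehyde and Smiles rearrangement with loss of SO2 and the tetrazolone should give the alkene, whose geometry is irrelevant because it is reduced next, while the dialkyl peroxide has no acidic α-hydrogen and should tolerate the brief low-temperature base.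

Step 24
Reactants: 32 tert-butyl{(2R)-2-[(3S,6S)-6-methyl-6-{(E)-2-[(1S,2R,4aS)-1,2,5,5-tetramethyl-1,2,3,4,4a,5,6,7-octahydronaphthalen-1-yl]ethenyl}-1,2-dioxan-3-yl]propoxy}diphenylsilane
Product: 33 tert-butyl{(2R)-2-[(3S,6R)-6-methyl-6-{2-[(1R,2R,4aS)-1,2,5,5-tetramethyl-1,2,3,4,4a,5,6,7-octahydronaphthalen-1-yl]ethyl}-1,2-dioxan-3-yl]propoxy}diphenylsilane
Conditions: KO2CN=NCO2K, AcOH, CH2Cl2/MeOH, 0 °C → rt, repeated charges
Reagents that add atoms: none
Why: Diimide reduction: concerted syn transfer of two hydrogen atoms from HN=NH should reduce the disubstituted C=C bond but neither the trisubstituted ring alkene nor the O–O bond.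

Step 25
Reactants: 33 tert-butyl{(2R)-2-[(3S,6R)-6-methyl-6-{2-[(1R,2R,4aS)-1,2,5,5-tetramethyl-1,2,3,4,4a,5,6,7-octahydronaphthalen-1-yl]ethyl}-1,2-dioxan-3-yl]propoxy}diphenylsilane
Product: 34 (2R)-2-[(3S,6R)-6-methyl-6-{2-[(1R,2R,4aS)-1,2,5,5-tetramethyl-1,2,3,4,4a,5,6,7-octahydronaphthalen-1-yl]ethyl}-1,2-dioxan-3-yl]propan-1-ol
Conditions: Bu4NF, AcOH, THF, 0 °C → rt
Reagents that add atoms: none
Why: Fluoride-mediated desilylation, buffered with acetic acid so that the peroxide is not exposed to strong base.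

Step 26
Reactants: 34 (2R)-2-[(3S,6R)-6-methyl-6-{2-[(1R,2R,4aS)-1,2,5,5-tetramethyl-1,2,3,4,4a,5,6,7-octahydronaphthalen-1-yl]ethyl}-1,2-dioxan-3-yl]propan-1-ol
Product: 36 mycaperoxide H, (2S)-2-[(3S,6R)-6-methyl-6-{2-[(1R,2R,4aS)-1,2,5,5-tetramethyl-1,2,3,4,4a,5,6,7-octahydronaphthalen-1-yl]ethyl}-1,2-dioxan-3-yl]propanoic acid, via aldehyde 35 (not isolated)
Conditions: TEMPO (20 mol %), PhI(OAc)2, MeCN/pH 7 buffer, rt
Reagents that add atoms: water, O
Why: Oxoammonium (TEMPO) oxidation with PhI(OAc)2 in wet acetonitrile should take the primary alcohol through the aldehyde hydrate to the acid under near-neutral conditions that spare the peroxide, the alkene and the α-stereocentre.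

**Compound list**

1 | methyl 4,4-dimethyl-5-oxopentanoate | COC(=O)CCC(C)(C)C=O | starting material
2 | methyl (5E)-6-iodo-4,4-dimethylhex-5-enoate | COC(=O)CCC(C)(C)/C=C/I | intermediate
3 | (Z)-prop-1-en-1-ylboronic acid | C/C=C\B(O)O | starting material
4 | methyl (5E,7Z)-4,4-dimethylnona-5,7-dienoate | COC(=O)CCC(C)(C)/C=C/C=C\C | intermediate
5 | (5E,7Z)-N-methoxy-N,4,4-trimethylnona-5,7-dienamide | CON(C)C(=O)CCC(C)(C)/C=C/C=C\C | intermediate
6 | prop-1-yn-1-ylmagnesium bromide | CC#C[Mg]Br | starting material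
7 | (8E,10Z)-7,7-dimethyldodeca-8,10-dien-2-yn-4-one | CC#CC(=O)CCC(C)(C)/C=C/C=C\C | intermediate
8 | (4R,8E,10Z)-7,7-dimethyldodeca-8,10-dien-2-yn-4-ol | CC#C[C@H](O)CCC(C)(C)/C=C/C=C\C | intermediate
9 | (4R,8E,10Z)-7,7-dimethyldodeca-8,10-dien-2-yn-4-yl methanesulfonate | CC#C[C@H](OS(C)(=O)=O)CCC(C)(C)/C=C/C=C\C | intermediate
10 | methyl (aS,8E,10Z)-2,7,7-trimethyldodeca-2,3,8,10-tetraenoate (P helicity) | COC(=O)C(C)=[C@@]=C([H])CCC(C)(C)/C=C/C=C\C | intermediate
11 | methyl (1R,2R,4aS)-1,2,5,5-tetramethyl-1,2,4a,5,6,7-hexahydronaphthalene-1-carboxylate | COC(=O)[C@@]1(C)C2=CCCC(C)(C)[C@@H]2C=C[C@H]1C | intermediate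
12 | methyl (1R,2R,4aS)-1,2,5,5-tetramethyl-1,2,3,4,4a,5,6,7-octahydronaphthalene-1-carboxylate | COC(=O)[C@@]1(C)C2=CCCC(C)(C)[C@@H]2CC[C@H]1C | intermediate
13 | [(1R,2R,4aS)-1,2,5,5-tetramethyl-1,2,3,4,4a,5,6,7-octahydronaphthalen-1-yl]methanol | OC[C@@]1(C)C2=CCCC(C)(C)[C@@H]2CC[C@H]1C | intermediate
14 | 1-phenyl-5-({[(1R,2R,4aS)-1,2,5,5-tetramethyl-1,2,3,4,4a,5,6,7-octahydronaphthalen-1-yl]methyl}sulfanyl)-1H-tetrazole | C(Sc1nnnn1-c1ccccc1)[C@@]1(C)C2=CCCC(C)(C)[C@@H]2CC[C@H]1C | intermediate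
15 | 1-phenyl-5-({[(1R,2R,4aS)-1,2,5,5-tetramethyl-1,2,3,4,4a,5,6,7-octahydronaphthalen-1-yl]methyl}sulfinyl)-1H-tetrazole (both configurations at sulfur) | O=S(C[C@@]1(C)C2=CCCC(C)(C)[C@@H]2CC[C@H]1C)c1nnnn1-c1ccccc1 | intermediate
16 | 1-phenyl-5-({[(1R,2R,4aS)-1,2,5,5-tetramethyl-1,2,3,4,4a,5,6,7-octahydronaphthalen-1-yl]methyl}sulfonyl)-1H-tetrazole | O=S(=O)(C[C@@]1(C)C2=CCCC(C)(C)[C@@H]2CC[C@H]1C)c1nnnn1-c1ccccc1 | intermediate
17 | (2E)-3,7-dimethylocta-2,6-dien-1-yl benzoate (geranyl benzoate) | CC(C)=CCC/C(C)=C/COC(=O)c1ccccc1 | starting material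
18 | (2E)-5-(5,5-dimethyl-1,2,4-trioxolan-3-yl)-3-methylpent-2-en-1-yl benzoate | CC1(C)OOC(CC/C(C)=C/COC(=O)c2ccccc2)O1 | intermediate
19 | (2E)-3-methyl-6-oxohex-2-en-1-yl benzoate | O=CCC/C(C)=C/COC(=O)c1ccccc1 | intermediate
20 | (4S)-4-benzyl-3-propanoyl-1,3-oxazolidin-2-one | CCC(=O)N1[C@@H](Cc2ccccc2)COC1=O | starting material
21 | (4S)-4-benzyl-3-{(1Z)-1-[(dibutylboranyl)oxy]prop-1-en-1-yl}-1,3-oxazolidin-2-one | C/C=C(\OB(CCCC)CCCC)N1[C@@H](Cc2ccccc2)COC1=O | intermediate
22 | (4S)-4-benzyl-3-[(2S,3R,6E)-8-(benzoyloxy)-3-hydroxy-2,6-dimethyloct-6-enoyl]-1,3-oxazolidin-2-one | O=C([C@@H](C)[C@H](O)CC/C(C)=C/COC(=O)c1ccccc1)N1[C@@H](Cc2ccccc2)COC1=O | intermediate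
23 | (2E,6R,7R)-6,8-dihydroxy-3,7-dimethyloct-2-en-1-yl benzoate | OC[C@@H](C)[C@H](O)CC/C(C)=C/COC(=O)c1ccccc1 | intermediate
24 | (2E,6R,7R)-8-[(tert-butyldiphenylsilyl)oxy]-6-hydroxy-3,7-dimethyloct-2-en-1-yl benzoate | CC(C)(C)[Si](OC[C@@H](C)[C@H](O)CC/C(C)=C/COC(=O)c1ccccc1)(c1ccccc1)c1ccccc1 | intermediate
25 | (2E,6R,7R)-8-[(tert-butyldiphenylsilyl)oxy]-6-[(methanesulfonyl)oxy]-3,7-dimethyloct-2-en-1-yl benzoate | CC(C)(C)[Si](OC[C@@H](C)[C@H](OS(C)(=O)=O)CC/C(C)=C/COC(=O)c1ccccc1)(c1ccccc1)c1ccccc1 | intermediate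
26 | (2R,3R,6E)-1-[(tert-butyldiphenylsilyl)oxy]-8-hydroxy-2,6-dimethyloct-6-en-3-yl methanesulfonate | CC(C)(C)[Si](OC[C@@H](C)[C@H](OS(C)(=O)=O)CC/C(C)=C/CO)(c1ccccc1)c1ccccc1 | intermediate
27 | (2R,3R)-1-[(tert-butyldiphenylsilyl)oxy]-5-[(2R,3R)-3-(hydroxymethyl)-2-methyloxiran-2-yl]-2-methylpentan-3-yl methanesulfonate | CC(C)(C)[Si](OC[C@@H](C)[C@H](OS(C)(=O)=O)CC[C@@]1(C)O[C@@H]1CO)(c1ccccc1)c1ccccc1 | intermediate
28 | (2R,3R,6S,7R)-1-[(tert-butyldiphenylsilyl)oxy]-6-hydroperoxy-7,8-dihydroxy-2,6-dimethyloctan-3-yl methanesulfonate | CC(C)(C)[Si](OC[C@@H](C)[C@H](OS(C)(=O)=O)CC[C@@](C)([C@H](O)CO)OO)(c1ccccc1)c1ccccc1 | intermediate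
29 | (1R)-1-[(3S,6S)-6-{(2R)-1-[(tert-butyldiphenylsilyl)oxy]propan-2-yl}-3-methyl-1,2-dioxan-3-yl]ethane-1,2-diol | C[C@H](CO[Si](c1ccccc1)(c1ccccc1)C(C)(C)C)[C@@H]1CC[C@@](C)([C@H](O)CO)OO1 | intermediate
30 | (3S,6S)-6-{(2R)-1-[(tert-butyldiphenylsilyl)oxy]propan-2-yl}-3-methyl-1,2-dioxane-3-carbaldehyde | C[C@H](CO[Si](c1ccccc1)(c1ccccc1)C(C)(C)C)[C@@H]1CC[C@@](C)(C=O)OO1 | intermediate
31 | potassium 1-[(3S,6S)-6-{(2R)-1-[(tert-butyldiphenylsilyl)oxy]propan-2-yl}-3-methyl-1,2-dioxan-3-yl]-2-[(1-phenyl-1H-tetrazol-5-yl)sulfonyl]-2-[(1R,2R,4aS)-1,2,5,5-tetramethyl-1,2,3,4,4a,5,6,7-octahydronaphthalen-1-yl]ethan-1-olate (both epimers at the two new centres) | C[C@H](CO[Si](c1ccccc1)(c1ccccc1)C(C)(C)C)[C@@H]1CC[C@@](C)(C([O-])C([C@@]2(C)C3=CCCC(C)(C)[C@@H]3CC[C@H]2C)S(=O)(=O)c2nnnn2-c2ccccc2)OO1.[K+] | intermediate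
32 | tert-butyl{(2R)-2-[(3S,6S)-6-methyl-6-{(E)-2-[(1S,2R,4aS)-1,2,5,5-tetramethyl-1,2,3,4,4a,5,6,7-octahydronaphthalen-1-yl]ethenyl}-1,2-dioxan-3-yl]propoxy}diphenylsilane | C[C@H](CO[Si](c1ccccc1)(c1ccccc1)C(C)(C)C)[C@@H]1CC[C@@](C)(/C=C/[C@@]2(C)C3=CCCC(C)(C)[C@@H]3CC[C@H]2C)OO1 | intermediate
33 | tert-butyl{(2R)-2-[(3S,6R)-6-methyl-6-{2-[(1R,2R,4aS)-1,2,5,5-tetramethyl-1,2,3,4,4a,5,6,7-octahydronaphthalen-1-yl]ethyl}-1,2-dioxan-3-yl]propoxy}diphenylsilane | C[C@H](CO[Si](c1ccccc1)(c1ccccc1)C(C)(C)C)[C@@H]1CC[C@@](C)(CC[C@@]2(C)C3=CCCC(C)(C)[C@@H]3CC[C@H]2C)OO1 | intermediate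
34 | (2R)-2-[(3S,6R)-6-methyl-6-{2-[(1R,2R,4aS)-1,2,5,5-tetramethyl-1,2,3,4,4a,5,6,7-octahydronaphthalen-1-yl]ethyl}-1,2-dioxan-3-yl]propan-1-ol | C[C@H](CO)[C@@H]1CC[C@@](C)(CC[C@@]2(C)C3=CCCC(C)(C)[C@@H]3CC[C@H]2C)OO1 | intermediate
35 | (2S)-2-[(3S,6R)-6-methyl-6-{2-[(1R,2R,4aS)-1,2,5,5-tetramethyl-1,2,3,4,4a,5,6,7-octahydronaphthalen-1-yl]ethyl}-1,2-dioxan-3-yl]propanal | C[C@H](C=O)[C@@H]1CC[C@@](C)(CC[C@@]2(C)C3=CCCC(C)(C)[C@@H]3CC[C@H]2C)OO1 | intermediate
36 | mycaperoxide H, (2S)-2-[(3S,6R)-6-methyl-6-{2-[(1R,2R,4aS)-1,2,5,5-tetramethyl-1,2,3,4,4a,5,6,7-octahydronaphthalen-1-yl]ethyl}-1,2-dioxan-3-yl]propanoic acid | C[C@H](C(=O)O)[C@@H]1CC[C@@](C)(CC[C@@]2(C)C3=CCCC(C)(C)[C@@H]3CC[C@H]2C)OO1 | target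

**Step count and risks**

Total step count: 26. Longest linear sequence: 16 steps (steps 1–12 and 23–26, from 1). The dioxane branch is 10 steps (13–22) and joins at step 23.

Steps most likely to fail:

1. Step 8 (Proposed new method). The (Z)-methyl diene may undergo a 1,5-hydrogen shift before it reaches the cycloaddition geometry, the diene may add in the ester-endo sense or to the unactivated C1=C10 π-bond, or the allene axis may racemise on heating. The fallback uses known reactions, sets out from 4 and comes back at 12, and makes the quaternary centre after the cycloaddition. LiAlH4 reduces 4 to (5E,7Z)-4,4-dimethylnona-5,7-dien-1-ol F1. I2, PPh3 and imidazole give (2Z,4E)-9-iodo-6,6-dimethylnona-2,4-diene F2. LiC≡CH·H2NCH2CH2NH2 in DMSO gives (7E,9Z)-6,6-dimethylundeca-7,9-dien-1-yne F3, and n-BuLi followed by ClCO2Me gives methyl (8E,10Z)-7,7-dimethyldodeca-8,10-dien-2-ynoate F4. The thermal intramolecular Diels–Alder reaction of this alkynoate, a linear dienophile with no endo/exo question, should give racemic methyl (2RS,4aSR)-2,5,5-trimethyl-2,4a,5,6,7,8-hexahydronaphthalene-1-carboxylate F5. Hydrogenation of its disubstituted alkene over RhCl(PPh3)3 and separation of the enantiomers on a chiral stationary phase give methyl (2R,4aS)-2,5,5-trimethyl-2,3,4,4a,5,6,7,8-octahydronaphthalene-1-carboxylate F6. Deconjugative α-methylation (LiN(i-Pr)2, DMPU, THF, −78 °C; MeI) then returns to 12: γ-deprotonation should occur at the C1 methylene cis to the ester, and methylation of the dienolate at C9 anti to the C8 methyl group.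

2. Step 23. The hindered sulfonyl carbanion may add too slowly to the α-quaternary aldehyde, so that self-condensation of the sulfone or base-induced cleavage of the peroxide takes over. The fallback sets out from 13 and comes back at 33, and replaces the sulfone by a phosphorus ylide. Tf2O and pyridine convert 13 into [(1R,2R,4aS)-1,2,5,5-tetramethyl-1,2,3,4,4a,5,6,7-octahydronaphthalen-1-yl]methyl trifluoromethanesulfonate F7. This alkylates PPh3 (toluene, 80 °C) to triphenyl{[(1R,2R,4aS)-1,2,5,5-tetramethyl-1,2,3,4,4a,5,6,7-octahydronaphthalen-1-yl]methyl}phosphonium trifluoromethanesulfonate F8. The ylide (NaN(SiMe3)2, THF, −78 °C) and 30 should give by Wittig olefination the (Z)-alkene tert-butyl{(2R)-2-[(3S,6S)-6-methyl-6-{(Z)-2-[(1S,2R,4aS)-1,2,5,5-tetramethyl-1,2,3,4,4a,5,6,7-octahydronaphthalen-1-yl]ethenyl}-1,2-dioxan-3-yl]propoxy}diphenylsilane F9, which diimide reduction as in step 24 converts into 33.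

3. Step 21. Base-induced fragmentation of the β-hydroxy hydroperoxide, or elimination of the mesylate, may compete with the 6-exo displacement. The fallback sets out from 28 and comes back at 29, and closes the ring without a free β-hydroxyl group. 2-Methoxypropene and pyridinium p-toluenesulfonate convert 28 into (2R,3R,6S)-1-[(tert-butyldiphenylsilyl)oxy]-6-[(4R)-2,2-dimethyl-1,3-dioxolan-4-yl]-6-[(2-methoxypropan-2-yl)peroxy]-2-methylheptan-3-yl methanesulfonate F10. Methanolysis of the more labile peroxyketal (pyridinium p-toluenesulfonate, MeOH, 0 °C) frees (2R,3R,6S)-1-[(tert-butyldiphenylsilyl)oxy]-6-[(4R)-2,2-dimethyl-1,3-dioxolan-4-yl]-6-hydroperoxy-2-methylheptan-3-yl methanesulfonate F11. KOt-Bu and 18-crown-6 close the ring to tert-butyl{(2R)-2-[(3S,6S)-6-[(4R)-2,2-dimethyl-1,3-dioxolan-4-yl]-6-methyl-1,2-dioxan-3-yl]propoxy}diphenylsilane F12, and aqueous AcOH removes the acetonide to give 29.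

**Further compounds**

F1 | step 8 | (5E,7Z)-4,4-dimethylnona-5,7-dien-1-ol | OCCCC(C)(C)/C=C/C=C\C
F2 | step 8 | (2Z,4E)-9-iodo-6,6-dimethylnona-2,4-diene | ICCCC(C)(C)/C=C/C=C\C
F3 | step 8 | (7E,9Z)-6,6-dimethylundeca-7,9-dien-1-yne | C#CCCCC(C)(C)/C=C/C=C\C
F4 | step 8 | methyl (8E,10Z)-7,7-dimethyldodeca-8,10-dien-2-ynoate | COC(=O)C#CCCCC(C)(C)/C=C/C=C\C
F5 | step 8 | racemic methyl (2RS,4aSR)-2,5,5-trimethyl-2,4a,5,6,7,8-hexahydronaphthalene-1-carboxylate (one enantiomer written) | COC(=O)C1=C2CCCC(C)(C)[C@@H]2C=C[C@H]1C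
F6 | step 8 | methyl (2R,4aS)-2,5,5-trimethyl-2,3,4,4a,5,6,7,8-octahydronaphthalene-1-carboxylate (formed as the racemate, then resolved) | COC(=O)C1=C2CCCC(C)(C)[C@@H]2CC[C@H]1C
F7 | step 23 | [(1R,2R,4aS)-1,2,5,5-tetramethyl-1,2,3,4,4a,5,6,7-octahydronaphthalen-1-yl]methyl trifluoromethanesulfonate | O=S(=O)(OC[C@@]1(C)C2=CCCC(C)(C)[C@@H]2CC[C@H]1C)C(F)(F)F
F8 | step 23 | triphenyl{[(1R,2R,4aS)-1,2,5,5-tetramethyl-1,2,3,4,4a,5,6,7-octahydronaphthalen-1-yl]methyl}phosphonium trifluoromethanesulfonate | C([C@@]1(C)C2=CCCC(C)(C)[C@@H]2CC[C@H]1C)[P+](c1ccccc1)(c1ccccc1)c1ccccc1.[O-]S(=O)(=O)C(F)(F)F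
F9 | step 23 | tert-butyl{(2R)-2-[(3S,6S)-6-methyl-6-{(Z)-2-[(1S,2R,4aS)-1,2,5,5-tetramethyl-1,2,3,4,4a,5,6,7-octahydronaphthalen-1-yl]ethenyl}-1,2-dioxan-3-yl]propoxy}diphenylsilane | C[C@H](CO[Si](c1ccccc1)(c1ccccc1)C(C)(C)C)[C@@H]1CC[C@@](C)(/C=C\[C@@]2(C)C3=CCCC(C)(C)[C@@H]3CC[C@H]2C)OO1
F10 | step 21 | (2R,3R,6S)-1-[(tert-butyldiphenylsilyl)oxy]-6-[(4R)-2,2-dimethyl-1,3-dioxolan-4-yl]-6-[(2-methoxypropan-2-yl)peroxy]-2-methylheptan-3-yl methanesulfonate | CC(C)(C)[Si](OC[C@@H](C)[C@H](OS(C)(=O)=O)CC[C@@](C)([C@H]1COC(C)(C)O1)OOC(C)(C)OC)(c1ccccc1)c1ccccc1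
F11 | step 21 | (2R,3R,6S)-1-[(tert-butyldiphenylsilyl)oxy]-6-[(4R)-2,2-dimethyl-1,3-dioxolan-4-yl]-6-hydroperoxy-2-methylheptan-3-yl methanesulfonate | CC(C)(C)[Si](OC[C@@H](C)[C@H](OS(C)(=O)=O)CC[C@@](C)([C@H]1COC(C)(C)O1)OO)(c1ccccc1)c1ccccc1
F12 | step 21 | tert-butyl{(2R)-2-[(3S,6S)-6-[(4R)-2,2-dimethyl-1,3-dioxolan-4-yl]-6-methyl-1,2-dioxan-3-yl]propoxy}diphenylsilane | C[C@H](CO[Si](c1ccccc1)(c1ccccc1)C(C)(C)C)[C@@H]1CC[C@@](C)([C@H]2COC(C)(C)O2)OO1
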